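**Plan**

- Numbering: unprimed atoms belong to the flavanone (ring B carbons 1'–6'), double-primed atoms to the flavone.
- Retrosynthesis: remove the eight benzyl ethers, cut C2–C1' (arylboronic acid plus 5,7-bis(benzyloxy)chromone), then cut C4''–C4a'' and O1''–C2'' of the flavone pyranone, and last the biaryl bond C5'–C6''.
- Forward: a ring B iodide (from 5-chlorosalicylaldehyde) is coupled to the 4-position of a 3,5-bis(benzyloxy)phenol unit to give phenol 11; a β-keto ester then annulates the pyranone ring (O1'', C2'', C3'', C4'') onto it.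
- Enabling feature: in 11 the aryl group lies on the symmetry axis of the phloroglucinol-derived ring, so the two open ring carbons (later C4a'' and C8'') are equivalent. The only free hydroxyl is the one para to the aryl group (later O1''), so only the 6''-aryl flavone can form.
- The ring B chloride then becomes a boronic acid, a rhodium-catalysed asymmetric conjugate addition to the chromone builds the flavanone, and hydrogenolysis frees all phenols.
- Stereochemistry: the single stereocenter C2 (S) is set by the chiral catalyst in step 12 and is not touched afterwards.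

Key step: step 8

Remark: the (S)-configured biaryl bisphosphine is chosen by analogy with the known facial preference of (S)-biaryl bisphosphine aryl–rhodium species for cyclic enones (aryl to the Re face of C2 of the chromone); if the sense proved opposite, the mirror-image ligand would be used with no other change.

**Route**

Step 1
Reactants: 1 5-chloro-2-hydroxybenzaldehyde
Product: 2 5-chloro-2-hydroxy-3-iodobenzaldehyde
Conditions: NIS, AcOH, 40 °C
Reagents that add atoms: N-iodosuccinimide, O=C1CCC(=O)N1I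
Why: Electrophilic aromatic iodination should go only to C3, the one carbon ortho to the hydroxyl (its para position carries chlorine) and also meta to the formyl group.

Step 2
Reactants: 2 5-chloro-2-hydroxy-3-iodobenzaldehyde
Product: 4 5-chloro-3-iodobenzene-1,2-diol, via aryl formate 3 (not isolated)
Conditions: H2O2 (30% aq), NaOH, H2O/THF, 0 °C to rt; then dilute HCl
Reagents that add atoms: hydrogen peroxide, OO
Why: Dakin oxidation, in which hydroperoxide adds to the aldehyde, the electron-rich ortho-hydroxyaryl group migrates to oxygen, and formate 3 is saponified in the same alkaline medium.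

Step 3
Reactants: 4 5-chloro-3-iodobenzene-1,2-diol
Product: 5 1,2-bis(benzyloxy)-5-chloro-3-iodobenzene
Conditions: BnBr, K2CO3, DMF, 60 °C
Reagents that add atoms: benzyl bromide, BrCc1ccccc1
Why: Williamson etherification of both catechol hydroxyls, which also removes the air sensitivity of the catechol.

Step 4
Reactants: 6 3,5-bis(benzyloxy)phenol
Product: 7 [3,5-bis(benzyloxy)phenoxy]tri(propan-2-yl)silane
Conditions: i-Pr3SiCl, imidazole, DMF, rt
Reagents that add atoms: chlorotri(propan-2-yl)silane, CC(C)[Si](Cl)(C(C)C)C(C)C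
Why: Standard phenol silylation; the bulky silyl ether is a poor directing group and shields its two neighbouring ring carbons, leaving the carbon between the two benzyloxy groups as the site for metalation.

Step 5
Reactants: 7 [3,5-bis(benzyloxy)phenoxy]tri(propan-2-yl)silane; 5 1,2-bis(benzyloxy)-5-chloro-3-iodobenzene
Product: 10 {3,5-bis(benzyloxy)-4-[2,3-bis(benzyloxy)-5-chlorophenyl]phenoxy}tri(propan-2-yl)silane, via aryllithium 8 (not isolated), via arylzinc chloride 9 (not isolated)
Conditions: n-BuLi, THF, 0 °C; ZnCl2, 0 °C to rt; then 5, Pd2(dba)3 (cat.), RuPhos, THF, 55 °C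
Reagents that add atoms: none
Why: Directed ortho-metalation at the ring CH flanked by two coordinating benzyloxy groups, transmetalation to zinc and Negishi coupling should give the tri-ortho-substituted biaryl, because oxidative addition of zerovalent palladium to the iodide is far faster than to the chloride and dialkylbiarylphosphine ligands are known to join hindered 2,6-dialkoxyarylzinc reagents.

Step 6
Reactants: 10 {3,5-bis(benzyloxy)-4-[2,3-bis(benzyloxy)-5-chlorophenyl]phenoxy}tri(propan-2-yl)silane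
Product: 11 3,5-bis(benzyloxy)-4-[2,3-bis(benzyloxy)-5-chlorophenyl]phenol
Conditions: Bu4NF, AcOH, THF, 0 °C to rt
Reagents that add atoms: none
Why: Fluoride-driven cleavage of the aryl silyl ether, buffered with acetic acid so that the electron-rich phenoxide is not exposed to air oxidation.

Step 7
Reactants: 12 3,4-bis(benzyloxy)benzoic acid
Product: 15 ethyl 3-[3,4-bis(benzyloxy)phenyl]-3-oxopropanoate, via acyl imidazolide 13 (not isolated), via aroylmalonate half-ester 14 (not isolated)
Conditions: CDI, THF, rt; then KO2CCH2CO2Et, MgCl2, Et3N, MeCN, rt to 45 °C; 1 M HCl work-up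
Reagents that add atoms: potassium ethyl malonate, CCOC(=O)CC(=O)[O-].[K+]
Why: Masamune–Brooks homologation, in which the acyl imidazolide C-acylates the magnesium chelate of the malonate half-ester and the acidic work-up decarboxylates 14 to the β-keto ester.

Step 8
Reactants: 11 3,5-bis(benzyloxy)-4-[2,3-bis(benzyloxy)-5-chlorophenyl]phenol; 15 ethyl 3-[3,4-bis(benzyloxy)phenyl]-3-oxopropanoate
Product: 18 5,7-bis(benzyloxy)-6-[2,3-bis(benzyloxy)-5-chlorophenyl]-2-[3,4-bis(benzyloxy)phenyl]-4H-chromen-4-one, via aroylketene 16 (not isolated), via aryl 1,3-diketone 17 (not isolated)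
Conditions: 15 (2 equiv), Ph2O, 245 °C, argon sweep (−EtOH, −H2O)
Reagents that add atoms: none
Why: At 245 °C keto ester 15 loses ethanol to aroylketene 16, which is captured reversibly at the phenolic oxygen but productively at the ring carbon ortho to the free hydroxyl and para to a benzyloxy group of 11, forming C4''–C4a'' in diketone 17. The free hydroxyl then adds to the aryl ketone in a 6-exo-trig hemiketalisation and loss of water closes the pyranone (O1''–C2''), an irreversible aromatising step that drains the preceding equilibria. The closest known reaction is the Mentzer pyrone synthesis, the thermal condensation of phloroglucinol or of 3,5-dialkoxyphenols with aroylacetates to 5,7-dioxygenated flavones. No stereocenter is formed. The step needs site control in both the C-acylation and the ring closure: the 4-aryl group makes the two open ring carbons of 11 identical, and because the hydroxyl para to the aryl group is the only free one, the 6''-aryl flavone is the only chromone that can form, while the neutral, acid-free melt favours chromone over Pechmann-type coumarin closure.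

Step 9
Reactants: 18 5,7-bis(benzyloxy)-6-[2,3-bis(benzyloxy)-5-chlorophenyl]-2-[3,4-bis(benzyloxy)phenyl]-4H-chromen-4-one
Product: 19 5,7-bis(benzyloxy)-6-[2,3-bis(benzyloxy)-5-(4,4,5,5-tetramethyl-1,3,2-dioxaborolan-2-yl)phenyl]-2-[3,4-bis(benzyloxy)phenyl]-4H-chromen-4-one
Conditions: B2pin2, Pd2(dba)3 (cat.), XPhos, KOAc, 1,4-dioxane, 105 °C
Reagents that add atoms: bis(pinacolato)diboron, CC1(C)OB(B2OC(C)(C)C(C)(C)O2)OC1(C)C
Why: Miyaura borylation of an unhindered aryl chloride, for which the bulky dialkylbiarylphosphine/Pd2(dba)3 system is well established, with benzyl ethers and the flavone as spectators.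

Step 10
Reactants: 19 the pinacol boronate of step 9
Product: 20 {3,4-bis(benzyloxy)-5-[5,7-bis(benzyloxy)-2-[3,4-bis(benzyloxy)phenyl]-4-oxo-4H-chromen-6-yl]phenyl}boronic acid
Conditions: NaIO4, NH4OAc, acetone/THF/H2O, rt
Reagents that add atoms: water, O
Why: Periodate cleaves the pinacol released in the hydrolysis equilibrium (glycol cleavage), which pulls the boronic ester over to the free boronic acid needed for fast transmetalation in step 12.

Step 11
Reactants: 21 1-[2,4-bis(benzyloxy)-6-hydroxyphenyl]ethan-1-one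
Product: 23 5,7-bis(benzyloxy)-4H-chromen-4-one, via enaminone 22 (not isolated)
Conditions: Me2NCH(OMe)2, toluene, 100 °C; then conc. HCl, CH2Cl2, 40 °C
Reagents that add atoms: N,N-dimethylformamide dimethyl acetal, COC(OC)N(C)C
Why: Enaminone formation from the methyl ketone followed by acid-promoted addition of the phenol to the β-carbon and loss of dimethylamine is the standard chromone synthesis from ortho-hydroxyacetophenones.

Step 12
Reactants: 20 the arylboronic acid of step 10; 23 5,7-bis(benzyloxy)-4H-chromen-4-one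
Product: 24 (2S)-5,7-bis(benzyloxy)-2-{3,4-bis(benzyloxy)-5-[5,7-bis(benzyloxy)-2-[3,4-bis(benzyloxy)phenyl]-4-oxo-4H-chromen-6-yl]phenyl}-2,3-dihydro-4H-chromen-4-one
Conditions: [Rh(OH)(cod)]2 (cat.), (S)-6,6'-dimethoxy-2,2'-bis[bis(3,4,5-trifluorophenyl)phosphino]biphenyl, 23 (2 equiv), toluene/H2O, 30 °C
Reagents that add atoms: none
Why: Hayashi–Miyaura asymmetric 1,4-addition, in which the aryl group passes from boron to monovalent rhodium and inserts into C2=C3 of 23 on the Re face of C2 as dictated by the (S)-bisphosphine, setting C2 as S; the electron-poor ligand allows a low temperature that limits ring opening of the flavanone, and the 2-aryl-substituted flavone inside 20 is not an acceptor.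

Step 13
Reactants: 24 the octabenzyl ether of step 12
Product: 25 (2S)-2-{3,4-dihydroxy-5-[2-(3,4-dihydroxyphenyl)-5,7-dihydroxy-4-oxo-4H-chromen-6-yl]phenyl}-5,7-dihydroxy-2,3-dihydro-4H-chromen-4-one
Conditions: H2 (1 atm), Pd/C, THF/MeOH, rt
Reagents that add atoms: none
Why: Hydrogenolysis of the eight benzyl ethers under neutral conditions should leave the flavone double bond, both chelated carbonyls and the base-sensitive C2 stereocenter unchanged.

**Compound list**

1 | 5-chloro-2-hydroxybenzaldehyde | O=Cc1cc(Cl)ccc1O | starting material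
2 | 5-chloro-2-hydroxy-3-iodobenzaldehyde | O=Cc1cc(Cl)cc(I)c1O | intermediate
3 | 5-chloro-2-hydroxy-3-iodophenyl formate | O=COc1cc(Cl)cc(I)c1O | intermediate (not isolated)
4 | 5-chloro-3-iodobenzene-1,2-diol | Oc1cc(Cl)cc(I)c1O | intermediate
5 | 1,2-bis(benzyloxy)-5-chloro-3-iodobenzene | Clc1cc(I)c(OCc2ccccc2)c(OCc2ccccc2)c1 | intermediate
6 | 3,5-bis(benzyloxy)phenol | Oc1cc(OCc2ccccc2)cc(OCc2ccccc2)c1 | starting material
7 | [3,5-bis(benzyloxy)phenoxy]tri(propan-2-yl)silane | CC(C)[Si](Oc1cc(OCc2ccccc2)cc(OCc2ccccc2)c1)(C(C)C)C(C)C | intermediate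
8 | {2,6-bis(benzyloxy)-4-[tri(propan-2-yl)silyloxy]phenyl}lithium | [Li]c1c(OCc2ccccc2)cc(O[Si](C(C)C)(C(C)C)C(C)C)cc1OCc1ccccc1 | intermediate (not isolated)
9 | {2,6-bis(benzyloxy)-4-[tri(propan-2-yl)silyloxy]phenyl}zinc chloride | Cl[Zn]c1c(OCc2ccccc2)cc(O[Si](C(C)C)(C(C)C)C(C)C)cc1OCc1ccccc1 | intermediate (not isolated)
10 | {3,5-bis(benzyloxy)-4-[2,3-bis(benzyloxy)-5-chlorophenyl]phenoxy}tri(propan-2-yl)silane | CC(C)[Si](Oc1cc(OCc2ccccc2)c(-c2cc(Cl)cc(OCc3ccccc3)c2OCc2ccccc2)c(OCc2ccccc2)c1)(C(C)C)C(C)C | intermediate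
11 | 3,5-bis(benzyloxy)-4-[2,3-bis(benzyloxy)-5-chlorophenyl]phenol | Oc1cc(OCc2ccccc2)c(-c2cc(Cl)cc(OCc3ccccc3)c2OCc2ccccc2)c(OCc2ccccc2)c1 | intermediate
12 | 3,4-bis(benzyloxy)benzoic acid | OC(=O)c1ccc(OCc2ccccc2)c(OCc2ccccc2)c1 | starting material
13 | [3,4-bis(benzyloxy)phenyl](1H-imidazol-1-yl)methanone | O=C(c1ccc(OCc2ccccc2)c(OCc2ccccc2)c1)n1ccnc1 | intermediate (not isolated)
14 | 2-[3,4-bis(benzyloxy)benzoyl]-3-ethoxy-3-oxopropanoic acid (magnesium salt in the flask) | CCOC(=O)C(C(=O)O)C(=O)c1ccc(OCc2ccccc2)c(OCc2ccccc2)c1 | intermediate (not isolated)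
15 | ethyl 3-[3,4-bis(benzyloxy)phenyl]-3-oxopropanoate | CCOC(=O)CC(=O)c1ccc(OCc2ccccc2)c(OCc2ccccc2)c1 | intermediate
16 | 3-[3,4-bis(benzyloxy)phenyl]prop-1-ene-1,3-dione (aroylketene) | O=C=CC(=O)c1ccc(OCc2ccccc2)c(OCc2ccccc2)c1 | intermediate (not isolated)
17 | 1-{4,6-bis(benzyloxy)-5-[2,3-bis(benzyloxy)-5-chlorophenyl]-2-hydroxyphenyl}-3-[3,4-bis(benzyloxy)phenyl]propane-1,3-dione | O=C(CC(=O)c1ccc(OCc2ccccc2)c(OCc2ccccc2)c1)c1c(O)cc(OCc2ccccc2)c(-c2cc(Cl)cc(OCc3ccccc3)c2OCc2ccccc2)c1OCc1ccccc1 | intermediate (not isolated)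
18 | 5,7-bis(benzyloxy)-6-[2,3-bis(benzyloxy)-5-chlorophenyl]-2-[3,4-bis(benzyloxy)phenyl]-4H-chromen-4-one | O=c1cc(-c2ccc(OCc3ccccc3)c(OCc3ccccc3)c2)oc2cc(OCc3ccccc3)c(-c3cc(Cl)cc(OCc4ccccc4)c3OCc3ccccc3)c(OCc3ccccc3)c12 | intermediate
19 | 5,7-bis(benzyloxy)-6-[2,3-bis(benzyloxy)-5-(4,4,5,5-tetramethyl-1,3,2-dioxaborolan-2-yl)phenyl]-2-[3,4-bis(benzyloxy)phenyl]-4H-chromen-4-one | CC1(C)OB(c2cc(OCc3ccccc3)c(OCc3ccccc3)c(-c3c(OCc4ccccc4)cc4oc(-c5ccc(OCc6ccccc6)c(OCc6ccccc6)c5)cc(=O)c4c3OCc3ccccc3)c2)OC1(C)C | intermediate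
20 | {3,4-bis(benzyloxy)-5-[5,7-bis(benzyloxy)-2-[3,4-bis(benzyloxy)phenyl]-4-oxo-4H-chromen-6-yl]phenyl}boronic acid | OB(O)c1cc(OCc2ccccc2)c(OCc2ccccc2)c(-c2c(OCc3ccccc3)cc3oc(-c4ccc(OCc5ccccc5)c(OCc5ccccc5)c4)cc(=O)c3c2OCc2ccccc2)c1 | intermediate
21 | 1-[2,4-bis(benzyloxy)-6-hydroxyphenyl]ethan-1-one | CC(=O)c1c(O)cc(OCc2ccccc2)cc1OCc1ccccc1 | starting material
22 | (E)-1-[2,4-bis(benzyloxy)-6-hydroxyphenyl]-3-(dimethylamino)prop-2-en-1-one | CN(C)/C=C/C(=O)c1c(O)cc(OCc2ccccc2)cc1OCc1ccccc1 | intermediate (not isolated)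
23 | 5,7-bis(benzyloxy)-4H-chromen-4-one | O=c1ccoc2cc(OCc3ccccc3)cc(OCc3ccccc3)c12 | intermediate
24 | (2S)-5,7-bis(benzyloxy)-2-{3,4-bis(benzyloxy)-5-[5,7-bis(benzyloxy)-2-[3,4-bis(benzyloxy)phenyl]-4-oxo-4H-chromen-6-yl]phenyl}-2,3-dihydro-4H-chromen-4-one | O=C1C[C@@H](c2cc(OCc3ccccc3)c(OCc3ccccc3)c(-c3c(OCc4ccccc4)cc4oc(-c5ccc(OCc6ccccc6)c(OCc6ccccc6)c5)cc(=O)c4c3OCc3ccccc3)c2)Oc2cc(OCc3ccccc3)cc(OCc3ccccc3)c21 | intermediate
25 | (2S)-2-{3,4-dihydroxy-5-[2-(3,4-dihydroxyphenyl)-5,7-dihydroxy-4-oxo-4H-chromen-6-yl]phenyl}-5,7-dihydroxy-2,3-dihydro-4H-chromen-4-one | O=C1C[C@@H](c2cc(O)c(O)c(-c3c(O)cc4oc(-c5ccc(O)c(O)c5)cc(=O)c4c3O)c2)Oc2cc(O)cc(O)c21 | target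

**Count**

Total steps: 13. Longest linear sequence: 10 steps (1, 2, 3, 5, 6, 8, 9, 10, 12, 13).

**Steps most likely to fail**

Step 8. The ketene may be held at oxygen as the aryl ester without moving to carbon, closure may go the Pechmann way to a coumarin, and benzyl ethers may migrate or cleave in the hot phenolic melt. The fallback builds the same two bonds stepwise at low temperature and sets out from phenol 11. C-acetylation ortho to the hydroxyl with AcOH/(CF3CO)2O (then K2CO3/MeOH to cleave any aryl acetate) should give 1-{4,6-bis(benzyloxy)-5-[2,3-bis(benzyloxy)-5-chlorophenyl]-2-hydroxyphenyl}ethan-1-one F1. Its lithium dienolate (LiN(SiMe3)2, THF, −78 °C) would be C-aroylated with 3,4-bis(benzyloxy)benzoyl chloride F2, made from acid 12 with oxalyl chloride, to give diketone 17, here isolated. Cyclodehydration of 17 with TsOH in warm toluene returns to the route at flavone 18.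

Step 12. The boronic acid is the limiting, advanced partner and may protodeboronate before it transmetalates; facial control may be incomplete; and reversible opening of the flavanone to the 2'-hydroxychalcone would erode the configuration. The fallback gives up catalyst control and sets out from 20 and 23. A base-free addition with Pd(OCOCF3)2/2,2'-bipyridine in aqueous acetic acid/THF should give racemic 5,7-bis(benzyloxy)-2-{3,4-bis(benzyloxy)-5-[5,7-bis(benzyloxy)-2-[3,4-bis(benzyloxy)phenyl]-4-oxo-4H-chromen-6-yl]phenyl}-2,3-dihydro-4H-chromen-4-one F3. Preparative chromatography on a cellulose tris(3,5-dimethylphenylcarbamate) phase would separate the enantiomers, and the (2S)-enantiomer is compound 24.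

Step 5. n-BuLi may remove a benzylic proton (followed by Wittig rearrangement) instead of the ring proton between the two benzyloxy groups, and coupling at the doubly flanked zinc carbon may be slow enough for the chloride to start reacting. The fallback avoids metalating benzyl ethers and sets out from iodide 5.
- Commercial benzene-1,3,5-triol is converted with MOMCl/i-Pr2NEt into 1,3,5-tris(methoxymethoxy)benzene F4.
- Lithiation with n-BuLi and quenching with B(OMe)3 gives [2,4,6-tris(methoxymethoxy)phenyl]boronic acid F5.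
- Suzuki coupling with 5 (Pd(OAc)2, SPhos, K3PO4, toluene/H2O, 80 °C) gives 1,2-bis(benzyloxy)-5-chloro-3-[2,4,6-tris(methoxymethoxy)phenyl]benzene F6.
- HCl in MeOH frees 2-[2,3-bis(benzyloxy)-5-chlorophenyl]benzene-1,3,5-triol F7.
- One equivalent of i-Pr3SiCl/imidazole at low temperature silylates the least hindered hydroxyl, the one para to the aryl group, to give 2-[2,3-bis(benzyloxy)-5-chlorophenyl]-5-[tri(propan-2-yl)silyloxy]benzene-1,3-diol F8.
- Benzylation of the two remaining hydroxyls (BnBr, K2CO3, acetone) returns to the route at compound 10.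

**Further compounds**

F1 | step 8 | 1-{4,6-bis(benzyloxy)-5-[2,3-bis(benzyloxy)-5-chlorophenyl]-2-hydroxyphenyl}ethan-1-one | CC(=O)c1c(O)cc(OCc2ccccc2)c(-c2cc(Cl)cc(OCc3ccccc3)c2OCc2ccccc2)c1OCc1ccccc1
F2 | step 8 | 3,4-bis(benzyloxy)benzoyl chloride | O=C(Cl)c1ccc(OCc2ccccc2)c(OCc2ccccc2)c1
F3 | step 12 | racemic 5,7-bis(benzyloxy)-2-{3,4-bis(benzyloxy)-5-[5,7-bis(benzyloxy)-2-[3,4-bis(benzyloxy)phenyl]-4-oxo-4H-chromen-6-yl]phenyl}-2,3-dihydro-4H-chromen-4-one | O=C1CC(c2cc(OCc3ccccc3)c(OCc3ccccc3)c(-c3c(OCc4ccccc4)cc4oc(-c5ccc(OCc6ccccc6)c(OCc6ccccc6)c5)cc(=O)c4c3OCc3ccccc3)c2)Oc2cc(OCc3ccccc3)cc(OCc3ccccc3)c21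
F4 | step 5 | 1,3,5-tris(methoxymethoxy)benzene | COCOc1cc(OCOC)cc(OCOC)c1
F5 | step 5 | [2,4,6-tris(methoxymethoxy)phenyl]boronic acid | COCOc1cc(OCOC)c(B(O)O)c(OCOC)c1
F6 | step 5 | 1,2-bis(benzyloxy)-5-chloro-3-[2,4,6-tris(methoxymethoxy)phenyl]benzene | COCOc1cc(OCOC)c(-c2cc(Cl)cc(OCc3ccccc3)c2OCc2ccccc2)c(OCOC)c1
F7 | step 5 | 2-[2,3-bis(benzyloxy)-5-chlorophenyl]benzene-1,3,5-triol | Oc1cc(O)c(-c2cc(Cl)cc(OCc3ccccc3)c2OCc2ccccc2)c(O)c1
F8 | step 5 | 2-[2,3-bis(benzyloxy)-5-chlorophenyl]-5-[tri(propan-2-yl)silyloxy]benzene-1,3-diol | CC(C)[Si](Oc1cc(O)c(-c2cc(Cl)cc(OCc3ccccc3)c2OCc2ccccc2)c(O)c1)(C(C)C)C(C)C
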